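**Retrosynthetic overview**
1. Manniflavanone (10) comes from global hydrogenolytic debenzylation of tetra-O-benzyl biflavanone 9.
2. Unit B's chromanone ring is formed last, by condensation of deoxybenzoin 7 with an aryl aldehyde and 6-endo oxa-Michael closure, so C2''/C3'' end up trans.
3. Deoxybenzoin 7 comes from Friedel–Crafts acylation of phloroglucinol with aryl-acetic acid 5. Acid 5 comes from oxidative cleavage of the C8-allyl group of 4.
4. The key C8–C3'' bond is made by an aromatic Claisen [3,3] rearrangement of the 7-O-allyl ether of (+)-taxifolin. Unit A's rings and its (2R,3R) stereocentres are already present in bought (+)-taxifolin.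

**Assumptions**
- The 7-OH is the most acidic phenol, so one equivalent of allyl bromide alkylates it selectively.
- The Claisen gives mainly the C8 isomer; the C6 isomer is removed by chromatography.
- The 2,3-trans dihydroflavonol of unit A survives the mild conditions.
- Unit B's new centres are set trans by thermodynamics, but their absolute sense relative to unit A is not controlled. I assume the two trans diastereomers form roughly 1:1 and separate by preparative HPLC.

---

**Step 1**
Reactants: 1 (+)-taxifolin, (2R,3R)-3,5,7,3',4'-pentahydroxyflavanone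
Product: 2 (2R,3R)-7-(allyloxy)-2-(3,4-dihydroxyphenyl)-3,5-dihydroxychroman-4-one
Conditions: allyl bromide (1.05 equiv), K2CO3, acetone, 25 °C to 50 °C
Reagents that add atoms: allyl bromide, C=CCBr
Why: Williamson O-alkylation occurs at the most acidic phenol (7-OH). The 5-OH is chelated to the C4 carbonyl and the catechol and 3-OH are less reactive, and the stereocentres are untouched.

**Step 2**
Reactants: 2
Product: 3 (2R,3R)-7-(allyloxy)-2-[3,4-bis(benzyloxy)phenyl]-3,5-dihydroxychroman-4-one
Conditions: BnBr (2.2 equiv), K2CO3, DMF, 25 °C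
Reagents that add atoms: benzyl bromide, BrCc1ccccc1
Why: The catechol phenols are benzylated so they cannot undergo Claisen rearrangement or oxidation later. The chelated 5-OH and the secondary 3-OH do not react under these mild conditions, and the stereocentres are kept by avoiding strong base.

**Step 3**
Reactants: 3
Product: 4 (2R,3R)-8-allyl-2-[3,4-bis(benzyloxy)phenyl]-3,5,7-trihydroxychroman-4-one
Conditions: N,N-diethylaniline or NMP, microwave 190–200 °C, 1 h; chromatography to remove the 6-allyl isomer
Reagents that add atoms: none
Why: This is the key aromatic Claisen [3,3]-sigmatropic rearrangement. The allyl group migrates from O7 to the ortho carbon C8, forming the C8–CH2 bond that becomes the C8–C3'' bond, and the dienone tautomerises to the phenol. C8 is favoured because the C7–C8 bond has more double-bond character in the chromanone. No new stereocentre is formed.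

**Step 4**
Reactants: 4
Product: 5 2-{(2R,3R)-2-[3,4-bis(benzyloxy)phenyl]-3,5,7-trihydroxy-4-oxochroman-8-yl}acetic acid
Conditions: OsO4 (cat.), Oxone, DMF, 25 °C
Reagents that add atoms: Oxone, OOS(=O)(=O)[O-].[K+]; water, O
Why: Os-catalysed dihydroxylation, periodate-type cleavage and oxidation convert the terminal alkene into the carboxylic acid. This excises the spare allyl carbon, leaving Ar–CH2–CO2H, where the CH2 becomes C3'' and the acid carbon becomes C4''. The stereocentres are not involved.

**Step 5**
Reactants: 5; 6 phloroglucinol (benzene-1,3,5-triol)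
Product: 7 (2R,3R)-2-[3,4-bis(benzyloxy)phenyl]-3,5,7-trihydroxy-8-[2-oxo-2-(2,4,6-trihydroxyphenyl)ethyl]chroman-4-one
Conditions: BF3·OEt2, 70–80 °C, 2 h
Reagents that add atoms: none
Why: BF3-mediated Friedel–Crafts (Hoesch-type) acylation of the very nucleophilic phloroglucinol gives the 2',4',6'-trihydroxydeoxybenzoin; any coumaranone lactone from the 7-OH/acid also acts as the acyl donor. The stereocentres are not involved.

**Step 6**
Reactants: 7; 8 3,4-bis(benzyloxy)benzaldehyde
Product: 9 protected biflavanone, 8-[(2''R,3''S)-2''-(3,4-bis(benzyloxy)phenyl)-5'',7''-dihydroxy-4''-oxochroman-3''-yl]-(2R,3R)-2-[3,4-bis(benzyloxy)phenyl]-3,5,7-trihydroxychroman-4-one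
Conditions: piperidine (cat.), EtOH, 60–80 °C; then preparative HPLC to separate the 2''S,3''R epimer
Reagents that add atoms: none (water is lost)
Why: Knoevenagel/Claisen–Schmidt-type condensation gives the α-aryl 2'-hydroxychalcone, and reversible 6-endo oxa-Michael closure with enolisation at C3'' equilibrates to the 2'',3''-trans (diequatorial) flavanone. Unit A's (2R,3R) centres are unaffected; the two trans diastereomers are formed and the desired (2''R,3''S) one is isolated.

**Step 7**
Reactants: 9
Product: 10 manniflavanone
Conditions: H2 (1 atm), Pd(OH)2/C, THF/MeOH, 25 °C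
Reagents that add atoms: none (benzyl groups leave as toluene)
Why: Hydrogenolysis removes all four aryl benzyl ethers under neutral conditions without touching the aryl ketones, the 3-OH or the stereocentres, which gives the target.

---

**Compound list**

| # | Name | SMILES | Role |
|---|---|---|---|
| 1 | (+)-taxifolin (2R,3R) | O=C1c2c(O)cc(O)cc2O[C@H](c2ccc(O)c(O)c2)[C@H]1O | starting material |
| 2 | 7-O-allyl taxifolin | O=C1c2c(O)cc(OCC=C)cc2O[C@H](c2ccc(O)c(O)c2)[C@H]1O | intermediate |
| 3 | 7-O-allyl-3',4'-di-O-benzyl taxifolin | O=C1c2c(O)cc(OCC=C)cc2O[C@H](c2ccc(OCc3ccccc3)c(OCc3ccccc3)c2)[C@H]1O | intermediate |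
| 4 | 8-allyl-3',4'-di-O-benzyl taxifolin | O=C1c2c(O)cc(O)c(CC=C)c2O[C@H](c2ccc(OCc3ccccc3)c(OCc3ccccc3)c2)[C@H]1O | intermediate |
| 5 | taxifolin-8-yl acetic acid (3',4'-di-OBn) | O=C1c2c(O)cc(O)c(CC(=O)O)c2O[C@H](c2ccc(OCc3ccccc3)c(OCc3ccccc3)c2)[C@H]1O | intermediate |
| 6 | phloroglucinol | Oc1cc(O)cc(O)c1 | starting material |
| 7 | 2',4',6'-trihydroxy-deoxybenzoin-linked taxifolin | O=C1c2c(O)cc(O)c(CC(=O)c3c(O)cc(O)cc3O)c2O[C@H](c2ccc(OCc4ccccc4)c(OCc4ccccc4)c2)[C@H]1O | intermediate |
| 8 | 3,4-bis(benzyloxy)benzaldehyde | O=Cc1ccc(OCc2ccccc2)c(OCc2ccccc2)c1 | starting material |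
| 9 | tetra-O-benzyl biflavanone (2R,3R,2''R,3''S) | O=C1c2c(O)cc(O)c([C@@H]3C(=O)c4c(O)cc(O)cc4O[C@H]3c3ccc(OCc5ccccc5)c(OCc5ccccc5)c3)c2O[C@H](c2ccc(OCc3ccccc3)c(OCc3ccccc3)c2)[C@H]1O | intermediate |
| 10 | manniflavanone | O=C1c2c(O)cc(O)c([C@@H]3C(=O)c4c(O)cc(O)cc4O[C@H]3c3ccc(O)c(O)c3)c2O[C@H](c2ccc(O)c(O)c2)[C@H]1O | target |

**Total step count:** 7
**Longest linear sequence:** 7 steps (1 → 2 → 3 → 4 → 5 → 7 → 9 → 10); phloroglucinol and the aldehyde are convergent commercial partners.

**Three steps most likely to fail**
1. **Step 6** (condensation/cyclisation onto a hindered, 2,6-dioxygenated α-aryl ketone; dr at unit B and HPLC separation). Fallback: reverse the bond order. Perkin/Knoevenagel condensation of acid 5 with 8 gives the α-aryl cinnamic acid, then BF3-mediated acylation of phloroglucinol and in-situ cyclisation close unit B.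
2. **Step 3** (Claisen: C6/C8 selectivity, thermal epimerisation or alkene isomerisation of the 2,3-trans dihydroflavonol). Fallback: drop the sigmatropic step; brominate or iodinate C8 regioselectively and install the allyl group by Stille coupling with allyl-SnBu3 to reach 4.
3. **Step 5** (BF3 Friedel–Crafts on a benzylated dihydroflavonol, with coumaranone formation and possible debenzylation or epimerisation). Fallback: convert 5 to its Weinreb amide, protect the phenols, and acylate with lithiated tris(MOM)-phloroglucinol.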